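**Assumption (one line):** atoms carry lignan-style labels (C1 carbinol carbon, C2 the ArCH next to it, O3, C4H2, C5 ring-fusion CH, C6 the other ArCH, O7, C8H2; Ar = 3,4-dimethoxyphenyl), compounds carry plain numbers, and ClMe2SiOSiMe2H is bought or made from (HMe2Si)2O.

## Retrosynthetic overview

1. Ring B is opened last at O7–C8 (alkoxide displacing a primary tosylate); the C6–O bond and the C5–H come from a syn, O1-anchored hydrosilylation and C–Si to C–O oxidation of an exocyclic (Z)-arylidene.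
2. Ring A is opened at C2–O3 and C1–O: Sharpless epoxidation of one arm of a C2-symmetric (E,E)-diene diol, then invertive 5-endo opening by the hydroxymethyl of the other arm.
3. The diene diol comes from the bis(arylidene)succinate, made by double Stobbe condensation of veratraldehyde with dimethyl succinate.
4. Ring order forward: ring A (step 3), then ring B (step 5); all four stereocentres are set in C–O bond-forming events.

## Route

**Step 1**
Reactants: 1 veratraldehyde (2.2 equiv), 2 dimethyl succinate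
Product: 4 dimethyl (2E,3E)-2,3-bis(3,4-dimethoxybenzylidene)succinate, via disodium dicarboxylate 3 (not isolated)
Conditions: NaOMe (3 equiv), MeOH, reflux; evaporate; then MeI (5 equiv), DMF, 25 °C; crystallise
Reagents that add atoms: iodomethane, CI
Why: Double Stobbe condensation (aldol, lactonisation and E1cB ring opening on each side) gives the thermodynamic (E,E)-dianion, and SN2 O-methylation converts it into the crystalline diester; no stereocentre is formed.

**Step 2**
Reactants: 4 dimethyl (2E,3E)-2,3-bis(3,4-dimethoxybenzylidene)succinate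
Product: 5 (2E,3E)-2,3-bis(3,4-dimethoxybenzylidene)butane-1,4-diol
Conditions: i-Bu2AlH (5 equiv), CH2Cl2, −78 to 0 °C; aq. KNaC4H4O6
Reagents that add atoms: none
Why: 1,2-Reduction of both enoates by the aluminium hydride leaves the trisubstituted styrenes and their E geometry untouched.

**Step 3**
Reactants: 5 (2E,3E)-2,3-bis(3,4-dimethoxybenzylidene)butane-1,4-diol
Product: 7 (2R,3S,4Z)-2-(3,4-dimethoxyphenyl)-4-(3,4-dimethoxybenzylidene)-3-(hydroxymethyl)tetrahydrofuran-3-ol, via epoxy diol 6 (not isolated)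
Conditions: Ti(OiPr)4 (1.1 equiv), L-(+)-diethyl tartrate (1.3 equiv), t-BuOOH (1.05 equiv), 4 Å MS, CH2Cl2, −25 to 0 °C; aq. citric acid
Reagents that add atoms: tert-butyl hydroperoxide, CC(C)(C)OO
Why: Sharpless asymmetric epoxidation with L-(+)-tartrate gives the (2S,3S)-epoxide, as for (E)-2-substituted cinnamyl alcohols, and so fixes C1 (S); the tetravalent titanium then promotes anti 5-endo opening of the electron-rich benzylic C–O bond by the hydroxymethyl of the other arm, which inverts C2 to R with the aryl cis to the tertiary OH, and removes the primary allylic OH that would direct epoxidation of the second alkene.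

**Step 4**
Reactants: 7 (2R,3S,4Z)-2-(3,4-dimethoxyphenyl)-4-(3,4-dimethoxybenzylidene)-3-(hydroxymethyl)tetrahydrofuran-3-ol
Product: 8 [(2R,3S,4Z)-2-(3,4-dimethoxyphenyl)-4-(3,4-dimethoxybenzylidene)-3-hydroxytetrahydrofuran-3-yl]methyl 4-methylbenzenesulfonate
Conditions: TsCl (1.05 equiv), Et3N (1.5 equiv), Bu2SnO (2 mol %), CH2Cl2, 0 to 25 °C
Reagents that add atoms: p-toluenesulfonyl chloride, Cc1ccc(cc1)S(=O)(=O)Cl
Why: Stannylene-acetal-catalysed sulfonylation of a 1,2-diol is selective for the primary hydroxyl, so the tertiary OH stays free; the tosylate both blocks the face of C8 and is the later leaving group.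

**Step 5**
Reactants: 8 [(2R,3S,4Z)-2-(3,4-dimethoxyphenyl)-4-(3,4-dimethoxybenzylidene)-3-hydroxytetrahydrofuran-3-yl]methyl 4-methylbenzenesulfonate
Product: 12 (+)-gmelinol [(1S,2R,5R,6R)-2,6-bis(3,4-dimethoxyphenyl)-3,7-dioxabicyclo[3.3.0]octan-1-ol], via disiloxanyl ether 9 (not isolated), via cyclic disiloxane 10 (not isolated), via diol tosylate 11 (not isolated)
Conditions: ClMe2SiOSiMe2H, imidazole, CH2Cl2, 0 °C; filter; Pt2[(CH2=CHSiMe2)2O]3 (1 mol %), toluene, 60 °C; then 30% H2O2, KF, KHCO3, THF/MeOH, 40 °C; then K2CO3, 50 °C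
Reagents that add atoms: hydrogen peroxide, OO (the C6 oxygen; the disiloxane reagent supplies only the C5 hydrogen)
Why: Proposed new method: a disiloxanyl hydride tether on the tertiary C1 oxygen relays Si–H to the exocyclic alkene on the face of that oxygen only (Chalk–Harrod syn addition at zerovalent platinum, H to C5 and Si to the less hindered benzylic C6, through an unstrained seven-membered ring where the usual one-silicon tether would need a trans-fused five-membered ring), which sets C5 (R) and the C6–Si bond together, after which Tamao–Fleming oxidation converts C–Si into C–O with retention (C6 R) and the alkoxide closes ring B by 5-exo-tet Williamson displacement of the tosylate, leaving the aryl endo without any acid; the closest known reaction is the Tamao–Ito intramolecular hydrosilylation/oxidation of allylic and homoallylic alcohols through five-membered oxasilacycles.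

## Compound list

1 | 3,4-dimethoxybenzaldehyde (veratraldehyde) | COc1ccc(C=O)cc1OC | starting material
2 | dimethyl succinate | COC(=O)CCC(=O)OC | starting material
3 | disodium (2E,3E)-2,3-bis(3,4-dimethoxybenzylidene)succinate | [Na+].[Na+].COc1ccc(/C=C(C(=O)[O-])\C(C(=O)[O-])=C/c2ccc(OC)c(OC)c2)cc1OC | intermediate
4 | dimethyl (2E,3E)-2,3-bis(3,4-dimethoxybenzylidene)succinate | COc1ccc(/C=C(C(=O)OC)\C(C(=O)OC)=C/c2ccc(OC)c(OC)c2)cc1OC | intermediate
5 | (2E,3E)-2,3-bis(3,4-dimethoxybenzylidene)butane-1,4-diol | COc1ccc(/C=C(CO)\C(CO)=C/c2ccc(OC)c(OC)c2)cc1OC | intermediate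
6 | [(2S,3S)-3-(3,4-dimethoxyphenyl)-2-[(Z)-1-(3,4-dimethoxyphenyl)-3-hydroxyprop-1-en-2-yl]oxiran-2-yl]methanol | COc1ccc([C@@H]2O[C@]2(CO)/C(CO)=C\c2ccc(OC)c(OC)c2)cc1OC | intermediate
7 | (2R,3S,4Z)-2-(3,4-dimethoxyphenyl)-4-(3,4-dimethoxybenzylidene)-3-(hydroxymethyl)tetrahydrofuran-3-ol | COc1ccc([C@H]2OC/C(=C/c3ccc(OC)c(OC)c3)[C@]2(O)CO)cc1OC | intermediate
8 | [(2R,3S,4Z)-2-(3,4-dimethoxyphenyl)-4-(3,4-dimethoxybenzylidene)-3-hydroxytetrahydrofuran-3-yl]methyl 4-methylbenzenesulfonate | COc1ccc([C@H]2OC/C(=C/c3ccc(OC)c(OC)c3)[C@]2(O)COS(=O)(=O)c4ccc(C)cc4)cc1OC | intermediate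
9 | [(2R,3S,4Z)-2-(3,4-dimethoxyphenyl)-4-(3,4-dimethoxybenzylidene)-3-[(1,1,3,3-tetramethyldisiloxanyl)oxy]tetrahydrofuran-3-yl]methyl 4-methylbenzenesulfonate | COc1ccc([C@H]2OC/C(=C/c3ccc(OC)c(OC)c3)[C@]2(O[Si](C)(C)O[SiH](C)C)COS(=O)(=O)c4ccc(C)cc4)cc1OC | intermediate
10 | cyclic disiloxane: tosylate 8 with H added to C5 cis to the C1 oxygen and C6 bonded to SiMe2–O–SiMe2–O–C1 (seven-membered 1,3-dioxa-2,4-disilepane trans-fused at C1–C5; C1 S, C2 R, C5 S by priority change only, C6 R) | COc1ccc([C@H]2OC[C@@H]3[C@H](c4ccc(OC)c(OC)c4)[Si](C)(C)O[Si](C)(C)O[C@@]23COS(=O)(=O)c5ccc(C)cc5)cc1OC | intermediate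
11 | [(2R,3S,4R)-2-(3,4-dimethoxyphenyl)-4-[(R)-(3,4-dimethoxyphenyl)(hydroxy)methyl]-3-hydroxytetrahydrofuran-3-yl]methyl 4-methylbenzenesulfonate | COc1ccc([C@H]2OC[C@H]([C@@H](O)c3ccc(OC)c(OC)c3)[C@]2(O)COS(=O)(=O)c4ccc(C)cc4)cc1OC | intermediate
12 | (+)-gmelinol, (1S,2R,5R,6R)-2,6-bis(3,4-dimethoxyphenyl)-3,7-dioxabicyclo[3.3.0]octan-1-ol | COc1ccc([C@H]2OC[C@@H]3[C@H](c4ccc(OC)c(OC)c4)OC[C@]23O)cc1OC | target

## Count and risks

Total steps: 5. Longest linear sequence: 5.

**Step 5 (the proposed new step; highest risk).** The seven-membered hydrosilylation of a trisubstituted styrene may be slow. Reversible Pt–H addition could isomerise the (Z)-alkene, which would give the C6 epimer. The benzylic silane could also protodesilylate. The fallback uses known chemistry only, sets out from 7 and returns at 12. Hydroboration–oxidation of 7 (BH3·SMe2, THF, then NaBO3) gives the benzylic carbinol, (2R,3S)-2-(3,4-dimethoxyphenyl)-4-[(3,4-dimethoxyphenyl)(hydroxy)methyl]-3-(hydroxymethyl)tetrahydrofuran-3-ol F6, as a mixture at C5 and C6. MnO2 in CH2Cl2 oxidises only the benzylic alcohol to the aryl ketone. C5, now next to the carbonyl, equilibrates, and the ketone closes on the C8 hydroxyl to the cis-fused lactol (1S,2R,5S)-2,6-bis(3,4-dimethoxyphenyl)-3,7-dioxabicyclo[3.3.0]octane-1,6-diol F7. Et3SiH with BF3·OEt2 at −78 °C reduces the aryl oxocarbenium ion from the convex face, which leaves the aryl endo and gives 12.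

**Step 3.** The 1,4-diol may chelate titanium and lower the enantioselectivity. The second arm could be epoxidised before ring closure. The vinyl epoxide could also open in a vinylogous sense. The fallback sets out from 5 and returns at 7 through 6. Mono-silylation of 5 (NaH, t-BuMe2SiCl, THF) gives (2E,3E)-4-[(tert-butyldimethylsilyl)oxy]-2,3-bis(3,4-dimethoxybenzylidene)butan-1-ol F4. A standard catalytic Sharpless epoxidation of its single free allylic alcohol (Ti(OiPr)4, L-(+)-diethyl tartrate, t-BuOOH, 4 Å MS, −20 °C) gives the silyl-protected epoxy alcohol F5. Buffered Bu4NF frees the second hydroxyl to give 6, and pyridinium p-toluenesulfonate closes it to 7.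

**Step 1.** The one-pot double Stobbe condensation may stop at the mono-arylidene stage or give E/Z mixtures. The fallback sets out from 1 and returns at 4. Triphenylphosphine adds to dimethyl maleate to give the ylide dimethyl 2-(triphenylphosphoranylidene)succinate F1. Wittig reaction of F1 with 1 gives dimethyl (E)-2-(3,4-dimethoxybenzylidene)succinate F2. A single Stobbe condensation of F2 with a second equivalent of 1 (NaOMe, MeOH) gives the half ester (2E,3E)-2,3-bis(3,4-dimethoxybenzylidene)succinic acid monomethyl ester F3. MeI and K2CO3 in DMF convert F3 into 4.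

## Further compounds

F1 | step 1 | dimethyl 2-(triphenylphosphoranylidene)succinate | COC(=O)CC(=P(c1ccccc1)(c1ccccc1)c1ccccc1)C(=O)OC
F2 | step 1 | dimethyl (E)-2-(3,4-dimethoxybenzylidene)succinate | COC(=O)C/C(=C\c1ccc(OC)c(OC)c1)C(=O)OC
F3 | step 1 | (2E,3E)-2,3-bis(3,4-dimethoxybenzylidene)succinic acid monomethyl ester | COc1ccc(/C=C(C(=O)O)\C(C(=O)OC)=C/c2ccc(OC)c(OC)c2)cc1OC
F4 | step 3 | (2E,3E)-4-[(tert-butyldimethylsilyl)oxy]-2,3-bis(3,4-dimethoxybenzylidene)butan-1-ol | COc1ccc(/C=C(CO)\C(CO[Si](C)(C)C(C)(C)C)=C/c2ccc(OC)c(OC)c2)cc1OC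
F5 | step 3 | [(2S,3S)-2-[(Z)-3-[(tert-butyldimethylsilyl)oxy]-1-(3,4-dimethoxyphenyl)prop-1-en-2-yl]-3-(3,4-dimethoxyphenyl)oxiran-2-yl]methanol | COc1ccc([C@@H]2O[C@]2(CO)/C(CO[Si](C)(C)C(C)(C)C)=C\c2ccc(OC)c(OC)c2)cc1OC
F6 | step 5 | (2R,3S)-2-(3,4-dimethoxyphenyl)-4-[(3,4-dimethoxyphenyl)(hydroxy)methyl]-3-(hydroxymethyl)tetrahydrofuran-3-ol (mixture at C4 and the carbinol carbon) | COc1ccc([C@H]2OCC(C(O)c3ccc(OC)c(OC)c3)[C@]2(O)CO)cc1OC
F7 | step 5 | (1S,2R,5S)-2,6-bis(3,4-dimethoxyphenyl)-3,7-dioxabicyclo[3.3.0]octane-1,6-diol (anomeric mixture at C6) | COc1ccc([C@H]2OC[C@@H]3C(O)(c4ccc(OC)c(OC)c4)OC[C@]23O)cc1OC
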